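**Retrosynthetic overview**
- Last step: BBr3 O-demethylation of the ring-A mono-methyl ether of the target; the methyl masks the one OH that must not direct bromination.
- Four of the five C–Br bonds come from one fourfold ortho-bromination of a bisphenol in which each ring has one free OH with a blocked para position; the fifth Br (ortho to the ether O on ring B) is carried from the start.
- Key C–O bond (new step): 4-(benzyloxy)-2-bromophenol plus 3-bromo-4,4-dimethoxycyclohexadienone by addition–elimination at the β-bromo enone, then Zn/AcOH rearomatisation (a formal SNAr on 3-bromo-4-methoxyphenol).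
- Building blocks: the quinone monoketal from 3-bromo-4-methoxyphenol (PhI(OAc)2/MeOH) and the bromophenol from 4-(benzyloxy)phenol (NBS).
- Rings: none is constructed; both benzene rings are bought. Ring A is dearomatised in step 1 and rearomatised in step 3; ring B stays aromatic throughout.

Assumption: the target has no stereocentre, so the "single enantiomer" is the achiral compound itself; 3-bromo-4-methoxyphenol and 4-(benzyloxy)phenol are taken as catalogue chemicals.

**Step 1**
Reactants: 1 3-bromo-4-methoxyphenol
Product: 2 3-bromo-4,4-dimethoxycyclohexa-2,5-dien-1-one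
Conditions: PhI(OAc)2 (1.1 equiv), MeOH, 0 °C
Reagents that add atoms: methanol, SMILES CO
Why: Hypervalent-iodine oxidative dearomatisation of a p-alkoxyphenol (ligand exchange at I(III), loss of PhI, MeOH capture at the OMe-bearing para carbon) is a standard route to quinone monoketals and tolerates the ring bromide; no stereocentre is formed.

**Step 2**
Reactants: 3 4-(benzyloxy)phenol
Product: 4 4-(benzyloxy)-2-bromophenol
Conditions: NBS (1.0 equiv), i-Pr2NH (10 mol %), CH2Cl2, 0 °C, dark
Reagents that add atoms: N-bromosuccinimide, SMILES O=C1CCC(=O)N1Br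
Why: Electrophilic aromatic bromination in which the free OH is the strongest director and its para position is blocked, so one equivalent of NBS gives the mono-ortho-bromophenol and leaves the benzyl ether alone.

**Step 3**
Reactants: 2 3-bromo-4,4-dimethoxycyclohexa-2,5-dien-1-one; 4 4-(benzyloxy)-2-bromophenol
Product: 6 3-[4-(benzyloxy)-2-bromophenoxy]-4-methoxyphenol, via aryloxy quinone monoketal 5 (not isolated)
Conditions: K2CO3 (1.5 equiv), MeCN, 40 °C; then AcOH (10 equiv), Zn dust (5 equiv), 0 °C → rt, one pot
Reagents that add atoms: none
Why: Proposed new method: dearomative formal SNAr, in which C3 of 2 is the β-carbon of a β-bromo enone, so the phenoxide of 4 adds there and the enolate expels bromide irreversibly (addition–elimination, SNV) while attack at C5 is only a reversible oxa-Michael, and Zn/AcOH then delivers two electrons to the cross-conjugated dienone, which loses one methoxide and rearomatises without touching ArBr or OBn; the closest known reaction types are substitution of β-halo enones by phenoxides and Zn/AcOH reduction of p-quinol ethers and acetates, neither shown on a halogenated quinone monoketal as a way to make a diaryl ether at an electron-rich, non-activated aryl bromide position.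

**Step 4**
Reactants: 6 3-[4-(benzyloxy)-2-bromophenoxy]-4-methoxyphenol
Product: 7 3-(2-bromo-4-hydroxyphenoxy)-4-methoxyphenol
Conditions: BCl3 (3 equiv), C6HMe5 (3 equiv), CH2Cl2, −78 °C; then H2O
Reagents that add atoms: none
Why: Lewis-acid benzyl ether cleavage with pentamethylbenzene as a non-basic cation scavenger (Friedel–Crafts trapping of the benzyl cation) works at −78 °C, where the aryl methyl ether, the diaryl ether and the C–Br bond are inert.

**Step 5**
Reactants: 7 3-(2-bromo-4-hydroxyphenoxy)-4-methoxyphenol
Product: 8 2,6-dibromo-4-methoxy-3-(2,3,5-tribromo-4-hydroxyphenoxy)phenol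
Conditions: Br2 (4.2 equiv), AcOH–CH2Cl2, 0 °C → rt
Reagents that add atoms: bromine, SMILES BrBr
Why: Electrophilic aromatic substitution in which each ring has one free OH whose para position is blocked by an ether oxygen, so bromine enters the four ortho positions, and the resulting 2,6-dibromophenols are too deactivated for a fifth substitution ortho to OMe or OAr.

**Step 6**
Reactants: 8 2,6-dibromo-4-methoxy-3-(2,3,5-tribromo-4-hydroxyphenoxy)phenol
Product: 9 3,5-dibromo-2-(2,3,5-tribromo-4-hydroxyphenoxy)benzene-1,4-diol
Conditions: BBr3 (4 equiv), CH2Cl2, −78 °C → rt; then H2O, under Ar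
Reagents that add atoms: none
Why: BBr3 O-demethylation (O→B complexation, bromide SN2 at CH3) cleaves the aryl methyl ether while the diaryl ether and aryl bromides are inert, and the hydroquinone is released on hydrolytic work-up.

**Compound list**
1 | 3-bromo-4-methoxyphenol | COc1ccc(O)cc1Br | starting material
2 | 3-bromo-4,4-dimethoxycyclohexa-2,5-dien-1-one | COC1(OC)C=CC(=O)C=C1Br | intermediate
3 | 4-(benzyloxy)phenol | Oc1ccc(OCc2ccccc2)cc1 | starting material
4 | 4-(benzyloxy)-2-bromophenol | Oc1ccc(OCc2ccccc2)cc1Br | intermediate
5 | 3-[4-(benzyloxy)-2-bromophenoxy]-4,4-dimethoxycyclohexa-2,5-dien-1-one | COC1(OC)C=CC(=O)C=C1Oc1ccc(OCc2ccccc2)cc1Br | intermediate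
6 | 3-[4-(benzyloxy)-2-bromophenoxy]-4-methoxyphenol | COc1ccc(O)cc1Oc1ccc(OCc2ccccc2)cc1Br | intermediate
7 | 3-(2-bromo-4-hydroxyphenoxy)-4-methoxyphenol | COc1ccc(O)cc1Oc1ccc(O)cc1Br | intermediate
8 | 2,6-dibromo-4-methoxy-3-(2,3,5-tribromo-4-hydroxyphenoxy)phenol | COc1cc(Br)c(O)c(Br)c1Oc1cc(Br)c(O)c(Br)c1Br | intermediate
9 | 3,5-dibromo-2-(2,3,5-tribromo-4-hydroxyphenoxy)benzene-1,4-diol | Oc1cc(Br)c(O)c(Br)c1Oc1cc(Br)c(O)c(Br)c1Br | target

**Step count and risks**
Total step count: 6. Longest linear sequence: 5 (steps 1, 3, 4, 5, 6; the branch through steps 2, 3, 4, 5, 6 is equally long).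

The three steps most likely to fail are steps 3, 5 and 6.

Step 3 (the proposed new step) may fail for three reasons. The brominated β-carbon sits next to the quaternary ketal carbon and the nucleophile is an ortho-substituted phenoxide, so substitution may be slow. C-attack of the phenoxide may compete. The ketal may hydrolyse during the Zn/AcOH stage and give the unmasked hydroquinone. The fallback uses known chemistry, sets out from 4 and comes back at 6, so 1 and 2 are then not needed. Phenol 4 is coupled with commercial (5-formyl-2-methoxyphenyl)boronic acid (COc1ccc(C=O)cc1B(O)O) under Chan–Lam conditions (Cu(OAc)2, pyridine, 4 Å MS, CH2Cl2, air, rt) to give 3-[4-(benzyloxy)-2-bromophenoxy]-4-methoxybenzaldehyde F1. Baeyer–Villiger oxidation with mCPBA in CH2Cl2 gives 3-[4-(benzyloxy)-2-bromophenoxy]-4-methoxyphenyl formate F2, and K2CO3/MeOH methanolysis of the formate (Dakin sequence) gives 6.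

Step 5 may give mixtures by incomplete bromination at the two hindered positions (between OH and OAr on ring A, between OH and Br on ring B), by a fifth bromination ortho to OMe, or by oxidation of the p-alkoxyphenols to quinones. The fallback brominates the rings one at a time; it sets out from 6 and comes back at 8. NBS (2.05 equiv, CH2Cl2, 0 °C) brominates only the free-phenol ring of 6, because ring B is still a bis-ether, and gives 3-[4-(benzyloxy)-2-bromophenoxy]-2,6-dibromo-4-methoxyphenol F3. BCl3/C6HMe5 debenzylation as in step 4 gives 2,6-dibromo-3-(2-bromo-4-hydroxyphenoxy)-4-methoxyphenol F4. Br2 (2.1 equiv, AcOH) then brominates ring B alone, ring A being already deactivated, and gives 8.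

Step 6 runs on the penultimate, fully brominated compound. Prolonged BBr3/HBr exposure may cause partial protodebromination, and the hydroquinone product is air-sensitive. The fallback replaces Lewis-acid demethylation by oxidative demethylation and reduction; it sets out from 8 and comes back at 9. PhI(OAc)2 (1.05 equiv, MeCN/H2O, 0 °C) oxidises the more electron-rich p-methoxyphenol ring A, with loss of methanol, to 3,5-dibromo-2-(2,3,5-tribromo-4-hydroxyphenoxy)cyclohexa-2,5-diene-1,4-dione F5. Na2S2O4 (EtOAc/H2O, rt) reduces the quinone to 9. The selectivity rests on ring A being easier to oxidise than the tribrominated p-aryloxyphenol ring B.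

**Further compounds**
F1 | step 3 | 3-[4-(benzyloxy)-2-bromophenoxy]-4-methoxybenzaldehyde | COc1ccc(C=O)cc1Oc1ccc(OCc2ccccc2)cc1Br
F2 | step 3 | 3-[4-(benzyloxy)-2-bromophenoxy]-4-methoxyphenyl formate | COc1ccc(OC=O)cc1Oc1ccc(OCc2ccccc2)cc1Br
F3 | step 5 | 3-[4-(benzyloxy)-2-bromophenoxy]-2,6-dibromo-4-methoxyphenol | COc1cc(Br)c(O)c(Br)c1Oc1ccc(OCc2ccccc2)cc1Br
F4 | step 5 | 2,6-dibromo-3-(2-bromo-4-hydroxyphenoxy)-4-methoxyphenol | COc1cc(Br)c(O)c(Br)c1Oc1ccc(O)cc1Br
F5 | step 6 | 3,5-dibromo-2-(2,3,5-tribromo-4-hydroxyphenoxy)cyclohexa-2,5-diene-1,4-dione | O=C1C=C(Br)C(=O)C(Br)=C1Oc1cc(Br)c(O)c(Br)c1Br
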